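The plan cuts the pyranone away from ring A at two neighbouring atoms at once, the ether bond O1–C8a and the acyl bond C4–C4a. Because C8a and C4a are adjacent and C5, next to C4a, bears oxygen, ring A can enter as a C4a–C8a benzyne whose flanking alkoxy group sends a carboxylate oxygen to C8a, after which the acyl carbon shifts to C4a. One operation thus joins ring A, made from a mirror-symmetric phenol, to a ring B (Z)-2-methoxycinnamic acid that already holds C2, C3 with its methoxy group, C4, the prenyl group and the (S) side chain. The product is a 2'-hydroxy-α-methoxychalcone with unambiguous 5,6,7-oxygenation; the benzyne precursor is an ortho-silylaryl triflate.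

Key step: step 14

Remarks on the chemistry
- Protecting groups: the three phenols are carried as MOM ethers and the side-chain alcohol as a trityl ether. All four are inert to fluoride, organometallics and base and should fall together in dilute methanolic HCl at room temperature. An acetal on the aliphatic oxygen would need hot acid, which is the condition that turns an ortho-prenylphenol into a chroman.
- The only stereocentre is bought with methyl (R)-3-hydroxy-2-methylpropanoate. Its ester carbon becomes C2 of the butyl chain and its CH2O group stays, so no bond to the centre is ever made or broken; the descriptor changes from (R) to (S) through CIP priorities alone.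
- Ring C is dehydrogenated through a silyl enol ether and Pd(OAc)2 at room temperature, because hot quinone or iodine oxidants endanger the benzylic/allylic prenyl CH2 and the acetals.
- Assumption: if part of the chalcone closes to the flavanone under the conditions of the key step, both are taken on together, since the following step makes that flavanone in any case.
- ArB in the names below = 4-(methoxymethoxy)-3-(3-methylbut-2-en-1-yl)-5-[(3S)-3-methyl-4-(trityloxy)butyl]phenyl.

Step 1
Reactants: 1 2-methoxyresorcinol (2-methoxybenzene-1,3-diol)
Product: 2 bis-MOM ether (2-methoxy-1,3-bis(methoxymethoxy)benzene)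
Conditions: MOMCl (2.5 equiv), i-Pr2NEt (3 equiv), CH2Cl2, 0 °C → rt
Reagents that add atoms: chloromethyl methyl ether, COCCl
Why: Both phenols are O-alkylated by the reactive α-chloro ether under amine base (Williamson-type etherification), the methyl ether being inert.

Step 2
Reactants: 2 bis-MOM ether
Product: 4 symmetric phenol (4-methoxy-3,5-bis(methoxymethoxy)phenol), via arylboronate 3 (not isolated)
Conditions: [Ir(OMe)(cod)]2 (1.5 mol%), 4,4'-di-tert-butyl-2,2'-bipyridine (3 mol%), B2pin2 (0.6 equiv), THF, 80 °C; then aq NaOH, 30% H2O2, 0 °C → rt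
Reagents that add atoms: hydrogen peroxide, OO
Why: Iridium-catalysed C–H borylation is governed by sterics and should take the only ring hydrogen without an ortho neighbour (para to the methoxy group), and alkaline peroxide oxidation of the C–B bond then gives the phenol while the base-stable MOM ethers stay.

Step 3
Reactants: 4 symmetric phenol
Product: 5 bromophenol (2-bromo-4-methoxy-3,5-bis(methoxymethoxy)phenol)
Conditions: NBS (1.0 equiv), CH2Cl2, −78 → −20 °C
Reagents that add atoms: N-bromosuccinimide, O=C1CCC(=O)N1Br
Why: Electrophilic aromatic bromination ortho to the free hydroxyl; the two open positions are equivalent by symmetry and the para position is blocked, so one equivalent of NBS at low temperature should stop at the monobromide under acid-free conditions that spare the acetals.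

Step 4
Reactants: 5 bromophenol
Product: 6 silyl ether ([2-bromo-4-methoxy-3,5-bis(methoxymethoxy)phenoxy]trimethylsilane)
Conditions: (Me3Si)2NH (0.8 equiv), THF, 65 °C; evaporate
Reagents that add atoms: hexamethyldisilazane, C[Si](C)(C)N[Si](C)(C)C
Why: O-Silylation of the phenol by the disilazane with loss of ammonia needs neither acid nor added base and leaves a product that can be used after evaporation.

Step 5
Reactants: 6 silyl ether
Product: 9 aryne precursor (4-methoxy-3,5-bis(methoxymethoxy)-2-(trimethylsilyl)phenyl trifluoromethanesulfonate), via aryllithium 7 (not isolated), via lithium phenoxide 8 (not isolated)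
Conditions: n-BuLi (1.1 equiv), THF, −78 °C; then Tf2O (1.2 equiv), −78 → 0 °C
Reagents that add atoms: trifluoromethanesulfonic anhydride, O=S(=O)(OS(=O)(=O)C(F)(F)F)C(F)(F)F
Why: Bromine–lithium exchange is followed by 1,3-migration of silicon from oxygen to the lithiated carbon (retro-Brook rearrangement), and the phenoxide so formed is trapped by the anhydride, the standard entry to ortho-silylaryl triflates.

Step 6
Reactants: 10 hydroxy ester (methyl (R)-3-hydroxy-2-methylpropanoate)
Product: 11 trityl ether (methyl (R)-2-methyl-3-(trityloxy)propanoate)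
Conditions: Ph3CCl, Et3N, DMAP (cat.), CH2Cl2, rt
Reagents that add atoms: trityl chloride, ClC(c1ccccc1)(c1ccccc1)c1ccccc1
Why: SN1-type tritylation of the primary alcohol; the stereocentre, which comes with the chiral-pool ester, is not involved.

Step 7
Reactants: 11 trityl ether
Product: 12 aldehyde ((R)-2-methyl-3-(trityloxy)propanal)
Conditions: i-Bu2AlH (1.1 equiv), CH2Cl2, −78 °C; MeOH, then aq KNaC4H4O6
Reagents that add atoms: none
Why: Partial reduction of the ester should stop at the aluminium hemiacetal at −78 °C and release the aldehyde on work-up; the α-stereocentre is expected to hold if the aldehyde is kept cold and used at once.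

Step 8
Reactants: 12 aldehyde
Product: 13 alkene ({[(2S)-2-methylbut-3-en-1-yl]oxy}triphenylmethane)
Conditions: Ph3PCH3Br, KN(SiMe3)2, THF, 0 °C; then 12, −78 → 0 °C
Reagents that add atoms: methyltriphenylphosphonium bromide, C[P+](c1ccccc1)(c1ccccc1)c1ccccc1.[Br-]
Why: Wittig methylenation with the non-stabilised ylide at low temperature should outrun enolisation of the aldehyde; no bond to the stereocentre changes, and the descriptor becomes (S) only because the vinyl group ranks below CH2O.

Step 9
Reactants: 14 3-bromo-4-hydroxybenzaldehyde; 15 3-chloro-3-methylbut-1-yne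
Product: 16 propargyl ether (3-bromo-4-[(2-methylbut-3-yn-2-yl)oxy]benzaldehyde)
Conditions: DBU (1.5 equiv), CuCl2·2H2O (1 mol%), MeCN, 0 °C → rt
Reagents that add atoms: none
Why: Copper-catalysed O-alkylation of the phenoxide by the tertiary propargylic chloride goes through a copper-bound propargyl/allenyl cation equivalent and is well suited to electron-poor phenols.

Step 10
Reactants: 16 propargyl ether
Product: 18 prenyl phenol (3-bromo-4-hydroxy-5-(3-methylbut-2-en-1-yl)benzaldehyde), via allyl ether 17 (not isolated)
Conditions: H2 (1 atm), Pd/CaCO3 poisoned with Pb(OAc)2, quinoline, EtOAc, rt; filter, exchange solvent; o-xylene, 130 °C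
Reagents that add atoms: none
Why: Semihydrogenation over the poisoned palladium catalyst (Lindlar reduction) gives the 1,1-dimethylallyl aryl ether, whose aromatic Claisen rearrangement can only end at the one free ortho carbon and delivers the linear prenyl group there.

Step 11
Reactants: 18 prenyl phenol
Product: 19 aryl bromide (3-bromo-4-(methoxymethoxy)-5-(3-methylbut-2-en-1-yl)benzaldehyde)
Conditions: MOMCl, i-Pr2NEt, CH2Cl2, 0 °C → rt
Reagents that add atoms: chloromethyl methyl ether, COCCl
Why: Williamson-type O-alkylation of the acidic phenol removes the acidic proton before the organometallic and basic steps.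

Step 12
Reactants: 13 alkene; 19 aryl bromide
Product: 21 ring B aldehyde (4-(methoxymethoxy)-3-(3-methylbut-2-en-1-yl)-5-[(3S)-3-methyl-4-(trityloxy)butyl]benzaldehyde), via alkylborane 20 (not isolated)
Conditions: 13 (1.5 equiv), 9-BBN-H dimer (0.65 equiv), THF, 0 °C → rt; then 3 M aq K3PO4, 19 (1.0 equiv), Pd(dppf)Cl2 (5 mol%), DMF, 60 °C
Reagents that add atoms: none
Why: anti-Markovnikov hydroboration of the terminal alkene gives the primary alkylborane, which should undergo B-alkyl Suzuki–Miyaura coupling with the aryl bromide; keeping the borane below the amount of 13 leaves no B–H for the aldehyde or the prenyl group of 19, and the stereocentre is a spectator.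

Step 13
Reactants: 21 ring B aldehyde; 22 methyl methoxyacetate
Product: 24 ring B acid ((2Z)-2-methoxy-3-(ArB)prop-2-enoic acid), via methyl ester 23 (not isolated)
Conditions: 22 (3 equiv), NaOMe (3 equiv), THF–MeOH, 0 → 50 °C; then 2 M aq NaOH, 50 °C; cold aq NaHSO4 to pH 3–4
Reagents that add atoms: sodium hydroxide, [Na+].[OH-]
Why: Aldol-type (Claisen–Schmidt) condensation of the ester enolate with the non-enolisable aldehyde and E1cB dehydration should give the thermodynamically preferred (Z)-α-methoxycinnamate (ester group trans to the aryl ring), and saponification in the same flask gives the acid.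

Step 14
Reactants: 9 aryne precursor; 24 ring B acid
Product: 26 chalcone ((2Z)-1-[6-hydroxy-3-methoxy-2,4-bis(methoxymethoxy)phenyl]-2-methoxy-3-(ArB)prop-2-en-1-one), via aryne 25 (not isolated)
Conditions: 9 (1.5 equiv), CsF (4 equiv), THF, 110 °C (sealed tube); aq NH4Cl
Reagents that add atoms: none
Why: Proposed new method: Fluoride turns acid 24 into its caesium carboxylate and, by attack at silicon with loss of triflate, releases benzyne 25; the carboxylate oxygen adds to the aryne carbon remote from the flanking OMOM group (future C8a), and the aryl anion left between the new ester oxygen and OMOM (future C4a) attacks the ester carbonyl through a transient four-membered alkoxide that collapses with C–O cleavage to the C4 ketone and the C8a phenoxide. The closest known reaction type is the aryne/carboxylic acid C–O insertion in which a fluoride-generated aryne and a benzoic, alkanoic, cinnamic or arylpropiolic acid give a 2-hydroxyaryl ketone; an α-alkoxycinnamic acid and a trioxygenated benzyne have not been shown in it, hence the label. No ring is closed (the four-membered alkoxide is only a transient) and no stereocentre is formed, while the (Z) double bond and the (3S) centre are not touched. The selectivity needed is regiochemical, and the σ-withdrawing OMOM group beside the triple bond secures it: as in 3-alkoxybenzynes generally it directs the nucleophile to the distal, less hindered carbon and leaves the charge ortho to oxygen. Acyl transfer must also outrun protonation of the aryl anion, which the proximity of the ester carbonyl and hot, weakly solvating THF with no proton source beyond the bifluoride formed from the acid should favour. Flavanone 27 formed by premature oxa-Michael closure of the product phenoxide would be carried on with 26, since step 15 makes it in any case.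

Step 15
Reactants: 26 chalcone
Product: 27 flavanone (3,6-dimethoxy-5,7-bis(methoxymethoxy)-2-(ArB)-2,3-dihydro-4H-chromen-4-one as a mixture of C2/C3 diastereomers)
Conditions: NaOAc, EtOH, 78 °C
Reagents that add atoms: none
Why: Base-mediated intramolecular oxa-Michael addition of the 2'-phenoxide to the enone (6-endo-trig) is the classical chalcone-to-flavanone isomerisation; the new centres at C2 and C3 form without control, which is of no consequence because both become sp2 in step 16.

Step 16
Reactants: 27 flavanone
Product: 29 protected flavone (3,6-dimethoxy-5,7-bis(methoxymethoxy)-2-(ArB)-4H-chromen-4-one), via silyl enol ether 28 (not isolated)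
Conditions: Me3SiCl (1.5 equiv), LiN(SiMe3)2 (1.3 equiv), THF, −78 °C; evaporate; then Pd(OAc)2 (1.1 equiv), MeCN, rt
Reagents that add atoms: none
Why: Deprotonation at C3, the only α-position, with the silyl chloride already present should trap the enolate before it can expel the phenoxide, and Saegusa–Ito oxidation (palladation at C3 on the face anti to the C2 aryl group, then β-hydride elimination of the syn H–C2) gives the flavone under conditions that should leave the trisubstituted prenyl alkene, the acetals and the trityl ether alone.

Step 17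
Reactants: 29 protected flavone
Product: 30 target (5,7-dihydroxy-2-{4-hydroxy-3-[(3S)-4-hydroxy-3-methylbutyl]-5-(3-methylbut-2-en-1-yl)phenyl}-3,6-dimethoxy-4H-chromen-4-one)
Conditions: HCl (1.25 M in MeOH), THF–MeOH, rt
Reagents that add atoms: none
Why: Acid-catalysed transacetalisation of the three aryl MOM ethers and SN1 methanolysis of the trityl ether should all proceed at room temperature, mild enough that the prenyl group beside the liberated 4'-OH should not cyclise; the (S) centre is remote from every reacting site.

Compound list
1 | 2-methoxybenzene-1,3-diol | COc1c(O)cccc1O | starting material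
2 | 2-methoxy-1,3-bis(methoxymethoxy)benzene | COCOc1cccc(OCOC)c1OC | intermediate
3 | 2-[4-methoxy-3,5-bis(methoxymethoxy)phenyl]-4,4,5,5-tetramethyl-1,3,2-dioxaborolane (not isolated) | COCOc1cc(B2OC(C)(C)C(C)(C)O2)cc(OCOC)c1OC | intermediate
4 | 4-methoxy-3,5-bis(methoxymethoxy)phenol | COCOc1cc(O)cc(OCOC)c1OC | intermediate
5 | 2-bromo-4-methoxy-3,5-bis(methoxymethoxy)phenol | COCOc1cc(O)c(Br)c(OCOC)c1OC | intermediate
6 | [2-bromo-4-methoxy-3,5-bis(methoxymethoxy)phenoxy]trimethylsilane | COCOc1cc(O[Si](C)(C)C)c(Br)c(OCOC)c1OC | intermediate
7 | [3-methoxy-2,4-bis(methoxymethoxy)-6-(trimethylsilyloxy)phenyl]lithium (not isolated) | COCOc1cc(O[Si](C)(C)C)c([Li])c(OCOC)c1OC | intermediate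
8 | lithium 4-methoxy-3,5-bis(methoxymethoxy)-2-(trimethylsilyl)phenoxide (not isolated) | [Li+].[O-]c1cc(OCOC)c(OC)c(OCOC)c1[Si](C)(C)C | intermediate
9 | 4-methoxy-3,5-bis(methoxymethoxy)-2-(trimethylsilyl)phenyl trifluoromethanesulfonate | COCOc1cc(OS(=O)(=O)C(F)(F)F)c([Si](C)(C)C)c(OCOC)c1OC | intermediate
10 | methyl (R)-3-hydroxy-2-methylpropanoate | COC(=O)[C@H](C)CO | starting material
11 | methyl (R)-2-methyl-3-(trityloxy)propanoate | COC(=O)[C@H](C)COC(c1ccccc1)(c1ccccc1)c1ccccc1 | intermediate
12 | (R)-2-methyl-3-(trityloxy)propanal | O=C[C@H](C)COC(c1ccccc1)(c1ccccc1)c1ccccc1 | intermediate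
13 | {[(2S)-2-methylbut-3-en-1-yl]oxy}triphenylmethane | C=C[C@H](C)COC(c1ccccc1)(c1ccccc1)c1ccccc1 | intermediate
14 | 3-bromo-4-hydroxybenzaldehyde | O=Cc1ccc(O)c(Br)c1 | starting material
15 | 3-chloro-3-methylbut-1-yne | CC(C)(Cl)C#C | starting material
16 | 3-bromo-4-[(2-methylbut-3-yn-2-yl)oxy]benzaldehyde | O=Cc1ccc(OC(C)(C)C#C)c(Br)c1 | intermediate
17 | 3-bromo-4-[(2-methylbut-3-en-2-yl)oxy]benzaldehyde (not isolated) | O=Cc1ccc(OC(C)(C)C=C)c(Br)c1 | intermediate
18 | 3-bromo-4-hydroxy-5-(3-methylbut-2-en-1-yl)benzaldehyde | O=Cc1cc(Br)c(O)c(CC=C(C)C)c1 | intermediate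
19 | 3-bromo-4-(methoxymethoxy)-5-(3-methylbut-2-en-1-yl)benzaldehyde | O=Cc1cc(Br)c(OCOC)c(CC=C(C)C)c1 | intermediate
20 | 9-[(3S)-3-methyl-4-(trityloxy)butyl]-9-borabicyclo[3.3.1]nonane (not isolated) | B1(CC[C@H](C)COC(c2ccccc2)(c2ccccc2)c2ccccc2)C2CCCC1CCC2 | intermediate
21 | 4-(methoxymethoxy)-3-(3-methylbut-2-en-1-yl)-5-[(3S)-3-methyl-4-(trityloxy)butyl]benzaldehyde | O=Cc1cc(CC=C(C)C)c(OCOC)c(CC[C@H](C)COC(c2ccccc2)(c2ccccc2)c2ccccc2)c1 | intermediate
22 | methyl 2-methoxyacetate | COCC(=O)OC | starting material
23 | methyl (2Z)-2-methoxy-3-{4-(methoxymethoxy)-3-(3-methylbut-2-en-1-yl)-5-[(3S)-3-methyl-4-(trityloxy)butyl]phenyl}prop-2-enoate (not isolated) | CO/C(=C\c1cc(CC=C(C)C)c(OCOC)c(CC[C@H](C)COC(c2ccccc2)(c2ccccc2)c2ccccc2)c1)C(=O)OC | intermediate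
24 | (2Z)-2-methoxy-3-{4-(methoxymethoxy)-3-(3-methylbut-2-en-1-yl)-5-[(3S)-3-methyl-4-(trityloxy)butyl]phenyl}prop-2-enoic acid | CO/C(=C\c1cc(CC=C(C)C)c(OCOC)c(CC[C@H](C)COC(c2ccccc2)(c2ccccc2)c2ccccc2)c1)C(=O)O | intermediate
25 | 4-methoxy-3,5-bis(methoxymethoxy)benzyne, 1,2-didehydrobenzene numbering (not isolated) | COCOC1=CC#CC(OCOC)=C1OC | intermediate
26 | (2Z)-1-[6-hydroxy-3-methoxy-2,4-bis(methoxymethoxy)phenyl]-2-methoxy-3-{4-(methoxymethoxy)-3-(3-methylbut-2-en-1-yl)-5-[(3S)-3-methyl-4-(trityloxy)butyl]phenyl}prop-2-en-1-one | COCOc1cc(O)c(C(=O)/C(OC)=C/c2cc(CC=C(C)C)c(OCOC)c(CC[C@H](C)COC(c3ccccc3)(c3ccccc3)c3ccccc3)c2)c(OCOC)c1OC | intermediate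
27 | 3,6-dimethoxy-5,7-bis(methoxymethoxy)-2-{4-(methoxymethoxy)-3-(3-methylbut-2-en-1-yl)-5-[(3S)-3-methyl-4-(trityloxy)butyl]phenyl}-2,3-dihydro-4H-chromen-4-one, C2 and C3 undefined (diastereomer mixture) | COc1c(OCOC)cc2OC(c3cc(CC=C(C)C)c(OCOC)c(CC[C@H](C)COC(c4ccccc4)(c4ccccc4)c4ccccc4)c3)C(OC)C(=O)c2c1OCOC | intermediate
28 | {[3,6-dimethoxy-5,7-bis(methoxymethoxy)-2-{4-(methoxymethoxy)-3-(3-methylbut-2-en-1-yl)-5-[(3S)-3-methyl-4-(trityloxy)butyl]phenyl}-2H-chromen-4-yl]oxy}trimethylsilane, C2 undefined (not isolated) | COc1c(OCOC)cc2OC(c3cc(CC=C(C)C)c(OCOC)c(CC[C@H](C)COC(c4ccccc4)(c4ccccc4)c4ccccc4)c3)C(OC)=C(O[Si](C)(C)C)c2c1OCOC | intermediate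
29 | 3,6-dimethoxy-5,7-bis(methoxymethoxy)-2-{4-(methoxymethoxy)-3-(3-methylbut-2-en-1-yl)-5-[(3S)-3-methyl-4-(trityloxy)butyl]phenyl}-4H-chromen-4-one | COc1c(OCOC)cc2oc(-c3cc(CC=C(C)C)c(OCOC)c(CC[C@H](C)COC(c4ccccc4)(c4ccccc4)c4ccccc4)c3)c(OC)c(=O)c2c1OCOC | intermediate
30 | 5,7-dihydroxy-2-{4-hydroxy-3-[(3S)-4-hydroxy-3-methylbutyl]-5-(3-methylbut-2-en-1-yl)phenyl}-3,6-dimethoxy-4H-chromen-4-one | COc1c(O)cc2oc(-c3cc(CC=C(C)C)c(O)c(CC[C@H](C)CO)c3)c(OC)c(=O)c2c1O | target

Total step count: 17. Longest linear sequence: 9 steps (for example from 14 through steps 9–17; the lines from 1 and from 10 are equally long).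

Steps most likely to fail

Step 14. The aryl anion formed after carboxylate addition may be protonated faster than it attacks the hindered ester carbonyl, so that the sequence stops at the aryl ester. The benzyne may also be consumed by the electron-rich enol ether or the prenyl alkene of the acid. The fallback uses known chemistry only; it sets out from bromophenol 5 and aldehyde 21 and comes back to the route at chalcone 26. Treatment of 5 with n-BuLi (2.1 equiv, THF, −78 °C) should deprotonate the phenol and exchange bromine for lithium to give lithium 2-lithio-4-methoxy-3,5-bis(methoxymethoxy)phenoxide F1. Acylation of F1 with N-methoxy-N-methyl-2-methoxyacetamide should give 1-[6-hydroxy-3-methoxy-2,4-bis(methoxymethoxy)phenyl]-2-methoxyethan-1-one F2. Claisen–Schmidt condensation of F2 with 21 (KOH, EtOH, rt) then gives 26. The free hydroxyl of F2 is again the one next to the ring C–H, so the oxygenation pattern stays fixed.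

Step 16. The C3 enolate may expel the C8a phenoxide (retro-oxa-Michael ring opening) before it is silylated, or palladium may be diverted by the prenyl alkene, so that dehydrogenation stalls and chalcone is returned. The fallback changes from an enolate/palladium route to a halogen-mediated oxidative cyclisation; it sets out from chalcone 26, passes by 27 and 28, and comes back at 29. Heating 26 with catalytic I2 in DMSO at about 110 °C should effect ring closure, iodination at C3 and loss of HI in one flask, with DMSO as the terminal oxidant. Loss of the C5 acetal under these conditions would not matter, because step 17 removes it anyway.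

Step 10. The alkyne may be over-reduced to the saturated ether, which cannot rearrange. The tertiary allyl aryl ether may also ionise and lose its five-carbon unit in competition with the sigmatropic shift, since the bromo-formyl phenoxide is a good leaving group. The fallback replaces the rearrangement by a cross-coupling; it sets out from 14 and comes back at 19. Iodination of 14 ortho to the hydroxyl (N-iodosuccinimide, MeCN, rt) should give 3-bromo-4-hydroxy-5-iodobenzaldehyde F3. MOM protection (MOMCl, i-Pr2NEt) gives 3-bromo-5-iodo-4-(methoxymethoxy)benzaldehyde F4. Stille coupling of F4 at the more reactive C–I bond with tributyl(3-methylbut-2-en-1-yl)stannane (Pd(PPh3)4, DMF, 60 °C) then gives 19, with the C–Br bond kept for step 12.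

Further compounds
F1 | step 14 | lithium 2-lithio-4-methoxy-3,5-bis(methoxymethoxy)phenoxide | [Li+].[O-]c1cc(OCOC)c(OC)c(OCOC)c1[Li]
F2 | step 14 | 1-[6-hydroxy-3-methoxy-2,4-bis(methoxymethoxy)phenyl]-2-methoxyethan-1-one | COCC(=O)c1c(O)cc(OCOC)c(OC)c1OCOC
F0 | step 16 | none | none
F3 | step 10 | 3-bromo-4-hydroxy-5-iodobenzaldehyde | O=Cc1cc(Br)c(O)c(I)c1
F4 | step 10 | 3-bromo-5-iodo-4-(methoxymethoxy)benzaldehyde | O=Cc1cc(Br)c(OCOC)c(I)c1
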